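**Strategy.** Everything rests on disconnecting the pyrrolidine ring (N1, C2, C3, C3a, C8a) at C3–C3a and N1–C8a. The C3a–C8a bond, shared by the pyrrolidine and indoline rings, is the latent C3=C2 π bond of an indole, and N1–C2–C3 is an aziridine. In one operation a chiral Cu(I) Lewis acid lets the 3-prenylindole open N-nosylaziridine at carbon: strain release builds the prenyl-bearing quaternary C3a, and the freed sulfonamide closes onto C8a, expanding the three-membered ring to the cis-fused pyrrolidine. The precursor is the flat, achiral 3-prenyl furo-fused 7-bromoindole that already carries the furan, the tertiary alcohol and the bromine.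

Key step: step 6

Remark on naming: "furoindole" means a 1H-indole fused across C4–C5 to a furan whose oxygen is bonded to indole C4 (a furo[2,3-e]indole); indole locants are kept and the furan carbons are C2′ (next to O) and C3′. The tricyclic aminal uses the usual pyrroloindoline locants (N1, C2, C3, C3a, C4–C7, C7a, N8, C8a).

Remark on step 6: the sense of induction of the Cu/bisphosphine catalyst on this substrate cannot be derived from first principles; both antipodes of Xyl-BINAP are commercial, and the one that leads to the (3aS,8aS) product is assigned by a first run.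

Remark on step 5: 1-(2-nitrophenylsulfonyl)aziridine is prepared in one step in case it is not stocked.

Step 1
Reactants: 1 4-bromo-3-nitrophenol
Product: 2 4-bromo-2-iodo-5-nitrophenol
Conditions: NIS (1.05 equiv), TsOH·H2O (10 mol %), MeCN, rt
Reagents that add atoms: N-iodosuccinimide, O=C1CCC(=O)N1I
Why: Electrophilic aromatic iodination under phenol control; the para position is blocked by Br and the ortho carbon between OH and NO2 is crowded, so iodine should enter at the free ortho carbon.

Step 2
Reactants: 2 4-bromo-2-iodo-5-nitrophenol; 3 2-methylbut-3-yn-2-ol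
Product: 5 2-(5-bromo-6-nitro-1-benzofuran-2-yl)propan-2-ol, via o-alkynylphenol 4 (not isolated)
Conditions: PdCl2(PPh3)2 (2 mol %), CuI (4 mol %), Et3N, DMF, rt then 55 °C
Reagents that add atoms: none
Why: Sonogashira coupling should take the C–I bond in preference to C–Br at room temperature, and the o-alkynylphenol, polarised by the para-nitro group, should then undergo Cu/base-mediated 5-endo-dig cycloisomerisation to the 2-substituted benzofuran (Castro–Stephens-type annulation).

Step 3
Reactants: 5 2-(5-bromo-6-nitro-1-benzofuran-2-yl)propan-2-ol; 6 vinylmagnesium bromide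
Product: 8 2-(7-bromofuroindol-2′-yl)propan-2-ol, via nitrosoarene 7 (not isolated)
Conditions: CH2=CHMgBr (4.2 equiv), THF, −45 °C; then sat. aq. NH4Cl
Reagents that add atoms: none
Why: Bartoli indole synthesis; the ortho bromine is the substituent this reaction requires, and the [3,3]-shift of the N-aryl-O-vinylhydroxylamine can only engage the single free ortho carbon (benzofuran C7), which places Br at indole C7 and the furan oxygen at indole C4, one extra equivalent of Grignard being consumed by the tertiary alcohol.

Step 4
Reactants: 8 2-(7-bromofuroindol-2′-yl)propan-2-ol; 9 prenyl bromide (1-bromo-3-methylbut-2-ene)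
Product: 10 2-[7-bromo-3-(3-methylbut-2-en-1-yl)furoindol-2′-yl]propan-2-ol
Conditions: Zn(OTf)2 (0.6 equiv), Bu4NI (0.5 equiv), iPr2NEt (1.1 equiv), toluene, rt
Reagents that add atoms: none
Why: Zinc triflate-mediated Friedel–Crafts-type C3-alkylation of an N–H indole with an allylic bromide (attack at the primary prenyl terminus) should favour C3 over N1, helped by the 7-bromine flanking N–H, while the amine base keeps the medium non-acidic for the tertiary furyl carbinol.

Step 5
Reactants: 11 2-bromoethylamine hydrobromide; 12 2-nitrobenzenesulfonyl chloride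
Product: 14 1-(2-nitrophenylsulfonyl)aziridine, via N-(2-bromoethyl)sulfonamide 13 (not isolated)
Conditions: K2CO3 (3.5 equiv), MeCN, 0 °C then 60 °C
Reagents that add atoms: none
Why: N-sulfonylation of the primary amine followed by base-induced 3-exo-tet displacement of bromide by the acidic sulfonamide nitrogen is the standard entry to N-sulfonylaziridines.

Step 6
Reactants: 10 2-[7-bromo-3-(3-methylbut-2-en-1-yl)furoindol-2′-yl]propan-2-ol; 14 1-(2-nitrophenylsulfonyl)aziridine
Product: 16 (3aS,8aS)-7-bromo-1-(2-nitrophenylsulfonyl)-3a-(3-methylbut-2-en-1-yl)-1,2,3,3a,8,8a-hexahydropyrrolo[2,3-b]indole bearing the 4,5-fused furan (O on C4) with 2-hydroxypropan-2-yl at C2′, via (S)-3H-indole sulfonamide 15 (not isolated)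
Conditions: [Cu(MeCN)4]PF6 (10 mol %), Xyl-BINAP (12 mol %; the enantiomer that gives the drawn configuration of 16), 14 (1.3 equiv), 4 Å MS, toluene, 25–40 °C
Reagents that add atoms: none
Why: The cationic Cu(I)–bisphosphine complex binds the sulfonamide of 14, and indole C3 of 10 opens the strained ring by SN2 attack at a CH2 carbon, which forms the C3a–C3 bond and the prenyl-bearing quaternary centre in 3H-indole 15; the copper sulfonamide then adds to the C2=N imine carbon, so the three-membered ring is expanded by two atoms (indole C2 and C3) into the pyrrolidine. The closest known reaction type is the Lewis acid-catalysed formal [3+2] annulation of 3-alkylindoles with N-acyl or N-sulfonyl aziridines, including Cu(I)/chiral bisphosphine variants that give pyrroloindolines enantioselectively from 2-arylaziridines. The pyrrolidine closes in a 5-exo-trig mode (N1 onto C8a, with the C8a=N8 bond exocyclic to the new ring). C3a is set by catalyst-controlled discrimination of the two faces of the planar indole in the C–C bond-forming step, and C8a follows from C3a because only the cis 5/5 ring fusion can form. The step needs C3 over N8 and C2 selectivity, which the enamine character of the 3-alkylindole, the C4 oxygen donor and the bromine beside N8 should secure. The prenyl olefin and the tertiary alcohol are far weaker nucleophiles toward the Cu-bound aziridine, and the mild Cu(I) acid should not ionise the furyl carbinol.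

Step 7
Reactants: 16 the N1-nosyl pyrroloindoline
Product: 17 (3aS,8aR)-7-bromo-3a-(3-methylbut-2-en-1-yl)-1,2,3,3a,8,8a-hexahydropyrrolo[2,3-b]indole bearing the 4,5-fused furan with 2-hydroxypropan-2-yl at C2′ (N1–H; same spatial arrangement as 16, the C8a descriptor changes only because N8 now outranks N1)
Conditions: PhSH (2 equiv), K2CO3 (3 equiv), DMF, rt
Reagents that add atoms: none
Why: Fukuyama denosylation; thiolate adds to the nitroarene (Meisenheimer complex, SNAr) and releases the amine and SO2 under conditions that leave the aryl bromide, the olefin, the aminal and the tertiary alcohol untouched, and no stereocentre is involved.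

Step 8
Reactants: 17 the N1–H pyrroloindoline
Product: 19 target CNP0306513.1, (3aS,8aS)-7-bromo-1-methyl-3a-(3-methylbut-2-en-1-yl)-1,2,3,3a,8,8a-hexahydropyrrolo[2,3-b]indole bearing the 4,5-fused furan (O on C4) with 2-hydroxypropan-2-yl at C2′, via N1-methyleneiminium ion 18 (not isolated)
Conditions: 37% aq. CH2O (1.1 equiv), NaBH(OAc)3 (1.5 equiv), AcOH (1 equiv), ClCH2CH2Cl, 0 °C
Reagents that add atoms: formaldehyde, C=O
Why: Reductive amination with one equivalent of formaldehyde should methylate the aliphatic secondary N1 selectively, because N8 is a weakly nucleophilic aniline nitrogen flanked by bromine and by the hindered aminal carbon, and the cis aminal keeps its configuration since C3a is quaternary.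

**Compound list**

1 | 4-bromo-3-nitrophenol | Oc1ccc(Br)c([N+](=O)[O-])c1 | starting material
2 | 4-bromo-2-iodo-5-nitrophenol | Oc1cc([N+](=O)[O-])c(Br)cc1I | intermediate
3 | 2-methylbut-3-yn-2-ol | CC(C)(O)C#C | starting material
4 | 4-bromo-2-(3-hydroxy-3-methylbut-1-yn-1-yl)-5-nitrophenol (not isolated) | CC(C)(O)C#Cc1cc(Br)c([N+](=O)[O-])cc1O | intermediate
5 | 2-(5-bromo-6-nitro-1-benzofuran-2-yl)propan-2-ol | CC(C)(O)c1cc2cc(Br)c([N+](=O)[O-])cc2o1 | intermediate
6 | vinylmagnesium bromide | C=C[Mg]Br | starting material
7 | 2-(5-bromo-6-nitroso-1-benzofuran-2-yl)propan-2-ol (not isolated) | CC(C)(O)c1cc2cc(Br)c(N=O)cc2o1 | intermediate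
8 | 2-(7-bromofuroindol-2′-yl)propan-2-ol (7-bromo-1H-indole, furan fused at C4–C5 with O on C4, CMe2OH on C2′) | CC(C)(O)c1cc2cc(Br)c3[nH]ccc3c2o1 | intermediate
9 | prenyl bromide (1-bromo-3-methylbut-2-ene) | CC(C)=CCBr | starting material
10 | 2-[7-bromo-3-(3-methylbut-2-en-1-yl)furoindol-2′-yl]propan-2-ol | CC(C)=CCc1c[nH]c2c(Br)cc3cc(C(C)(C)O)oc3c12 | intermediate
11 | 2-bromoethylamine hydrobromide | NCCBr.Br | starting material
12 | 2-nitrobenzenesulfonyl chloride | O=S(=O)(Cl)c1ccccc1[N+](=O)[O-] | starting material
13 | N-(2-bromoethyl)-2-nitrobenzenesulfonamide (not isolated) | O=S(=O)(NCCBr)c1ccccc1[N+](=O)[O-] | intermediate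
14 | 1-(2-nitrophenylsulfonyl)aziridine | O=S(=O)(N1CC1)c1ccccc1[N+](=O)[O-] | intermediate
15 | (S)-3-prenyl-3-[2-(2-nitrophenylsulfonylamino)ethyl]-3H-indole form of the furoindole (not isolated) | CC(C)=CC[C@@]1(CCNS(=O)(=O)c4ccccc4[N+](=O)[O-])C=Nc2c(Br)cc3cc(C(C)(C)O)oc3c12 | intermediate
16 | (3aS,8aS)-N1-(2-nitrophenylsulfonyl) pyrroloindoline | CC(C)=CC[C@@]12CCN(S(=O)(=O)c4ccccc4[N+](=O)[O-])[C@@H]1Nc1c(Br)cc3cc(C(C)(C)O)oc3c12 | intermediate
17 | (3aS,8aR)-N1–H pyrroloindoline | CC(C)=CC[C@@]12CCN[C@@H]1Nc1c(Br)cc3cc(C(C)(C)O)oc3c12 | intermediate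
18 | N1-methyleneiminium ion of 17 (not isolated) | CC(C)=CC[C@@]12CC[N+](=C)[C@@H]1Nc1c(Br)cc3cc(C(C)(C)O)oc3c12 | intermediate
19 | CNP0306513.1, (3aS,8aS)-N1-methyl pyrroloindoline | CC(C)=CC[C@@]12CCN(C)[C@@H]1Nc1c(Br)cc3cc(C(C)(C)O)oc3c12 | target

**Totals.** Total step count: 8. Longest linear sequence: 7 (steps 1–4 and 6–8; step 5 is a one-step side branch).

**Steps most likely to fail**

Step 6. The parent aziridine carries no stereocentre for the catalyst to recognise, so enantiofacial discrimination of the indole may be insufficient. SN2 opening at an unactivated primary carbon may also be sluggish with a soft Cu(I) acid. The fallback sets out from 8 and comes back at 19. Lewis acid-mediated C3-alkylation of 8 with commercial benzyl aziridine-1-carboxylate (Zn(OTf)2 cat.) should give the Nb-benzyloxycarbonyl tryptamine F1. Pd-catalysed enantioselective dearomative prenylation of F1 (prenyl methyl carbonate, Pd(0)/chiral phosphoramidite) should alkylate C3 at the primary terminus of the π-prenyl complex and close the carbamate nitrogen onto C2, giving the N1-benzyloxycarbonyl pyrroloindoline F2. Reduction of the carbamate with alane (AlH3·NMe2Et, THF), which spares the aryl bromide, should turn N–CO2Bn into N–CH3 and deliver 19 directly.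

Step 4. Alkylation may spread over N1, C2 and C3, may occur with allylic transposition (reverse prenyl), or may run on to the 3,3-dialkylated indolenine. Zn(II) may also ionise the tertiary furyl carbinol. The fallback sets out from 8 and comes back at 10. Pd(PPh3)4/Et3B-promoted C3-allylation of 8 with allyl alcohol should give the 3-allyl furoindole F3. Olefin cross-metathesis of F3 with excess 2-methyl-2-butene (Grubbs II catalyst, CH2Cl2, 40 °C) should convert the allyl into the prenyl group of 10.

Step 3. The Grignard reagent may reduce the nitro group to aniline or azo products, or add to the ring, instead of passing through the [3,3]-shift, leaving little indole. The fallback sets out from 5 and comes back at 8. Reduction of 5 (Fe, NH4Cl, EtOH/H2O) should give 2-(6-amino-5-bromo-1-benzofuran-2-yl)propan-2-ol F4. Iodination at the only free ortho carbon of the aniline (NIS, MeCN) should give the 7-iodo aniline F5. Sonogashira coupling at C–I with trimethylsilylacetylene should give the o-(trimethylsilylethynyl)aniline F6. TBAF in refluxing THF should then remove silicon and induce 5-endo-dig cyclisation of the amine onto the alkyne to give 8.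

Further compounds
F1 | step 6 | benzyl N-{2-[7-bromo-2′-(2-hydroxypropan-2-yl)furoindol-3-yl]ethyl}carbamate | O=C(NCCc1c[nH]c2c(Br)cc3cc(C(C)(C)O)oc3c12)OCc1ccccc1
F2 | step 6 | (3aS,8aS)-N1-benzyloxycarbonyl-7-bromo-3a-prenyl pyrroloindoline with the 4,5-fused furan carbinol | CC(C)=CC[C@@]12CCN(C(=O)OCc4ccccc4)[C@@H]1Nc1c(Br)cc3cc(C(C)(C)O)oc3c12
F3 | step 4 | 2-[3-allyl-7-bromofuroindol-2′-yl]propan-2-ol | C=CCc1c[nH]c2c(Br)cc3cc(C(C)(C)O)oc3c12
F4 | step 3 | 2-(6-amino-5-bromo-1-benzofuran-2-yl)propan-2-ol | CC(C)(O)c1cc2cc(Br)c(N)cc2o1
F5 | step 3 | 2-(6-amino-5-bromo-7-iodo-1-benzofuran-2-yl)propan-2-ol | CC(C)(O)c1cc2cc(Br)c(N)c(I)c2o1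
F6 | step 3 | 2-{6-amino-5-bromo-7-[(trimethylsilyl)ethynyl]-1-benzofuran-2-yl}propan-2-ol | CC(C)(O)c1cc2cc(Br)c(N)c(C#C[Si](C)(C)C)c2o1
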